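Time is the question: we want what stands in this flask at 40 h, and Monday's readings of this same flask stop at 15.0 h.

- Monday's: starting complex 20 mM; incoming ligand 60 mM; leaving ligand 10 mM; the very flask that is asked about, followed so far
- flask: starting complex 20 mM; incoming ligand 60.0 mM; leaving ligand 10.0 mM; time 40 h

Monday's run (percent of the starting complex charged)

| time / h | complex with two exchanged / % | starting complex / % |
|---|---|---|
| 3.00 | 23.7 | 9.7 |
| 6.00 | 23.1 | 2.6 |
| 10.0 | 18.2 | 1.0 |
| 12.0 | 15.7 | 0 |
| 15.0 | 13.6 | 0.1 |

(each reading ± 0.3 percentage points)

- what was read earlier has a scatter of 0.3 percentage points, one standard deviation
- a reading or a percentage of leaving ligand counts all its forms, free or not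

- green: doubling the dissolution coefficient of the leaving ligand, all else as stated
- violet: doubling the amount of incoming ligand, all else as stated
- red: doubling the solubility of the leaving ligand, all else as stated

- the complex with two exchanged standing at 40 h, as a percentage of the starting complex charged
- the change that raises the amount of complex with two exchanged at 40 h, in percent of the starting complex charged most ("none" if none brings more than 2 percentage points) (green / violet / red / none)
- amount of complex with two exchanged at 40 h, in percent of the starting complex charged, after violet

We keep one balance. Each exchange spends one incoming ligand, so c(incoming ligand) left equals its charge minus c(starting complex) charged times the mean exchanges per complex. The ceiling on that mean is the ligand budget, incoming ligand charged per starting complex charged, 3.00.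

At first the exchanges are quick: the starting complex reads 9.7% at 3.00 h. In the middle the complex with two exchanged reads 23.7%, then 23.1% at 6.00 h, so its peak reading lies near there. After that it falls, and we assume it passes on to a third exchange, the last one. Late in the run the budget matters. It equals the 3 sites per complex, so ligand left and open sites shrink together, like equal functional groups in step growth, and we expect the inverse of c(complex with two exchanged) to rise linearly. The readings at 10.0 h and 15.0 h, carried forward, give us 6.01%. Violet lifts the budget to 6.00, leaving 60.0 mM of ligand beyond the sites, so we expect the drain to go on and no gain. Green and red act on the leaving ligand, which stands outside this balance.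

The forecast says 9%, best change none, and 1% after violet. It stands higher than our figure, and in its words: “Return by released leaving ligand or a near plateau”.

The flask gives 5.26%, best change none, and 0% after violet, with 89.2% as complex with three exchanged at 40.0 h. Incoming ligand stands at 6.1% of its charge, so 2.82 of the budget is spent per complex. The budget also shows what would undo the forecast: the answer falls by 5 percentage points, away from the forecast's figure, at 73.2 mM of incoming ligand or 15.2 mM of starting complex, budgets of 3.66 and 3.94.

    2 starting complex → self-condensation product (k = 0.0160 /M/min)
    complex with two exchanged + incoming ligand → leaving ligand + complex with three exchanged (k = 0.230 /M/min)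
    crystals ⇌ leaving ligand, rate k3*(cs3 - [leaving ligand]) while solid is left; crystals form when [leaving ligand] > cs3 (solubility = 9.30 mM, k = 0.0360 /min)
    complex with one exchanged + incoming ligand → leaving ligand + complex with two exchanged (k = 0.150 /M/min)
    starting complex + incoming ligand → leaving ligand + complex with one exchanged (k = 0.320 /M/min)

Take a neighbouring flask, the same recipe with 36 mM of incoming ligand. Its budget is 1.80, less than 2, so the mean complex must stop short of two exchanges. It gives 24.1% at 40.0 h, with the incoming ligand, the limiting reagent there, at 0.12% of its charge and 1.80 exchanges counted per complex.

The earlier runs and the new flask are simulated on assumed constants, and the scatter is random.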